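The depside is cut at its aryl ester into a ring A acid and a ring B resorcylate, and ring B is built from open-chain pieces. Its substitution pattern, the C1 carboxyl flanked by the C2 oxygen and the C6 pentyl group with a second oxygen at C4, maps onto dibenzyl malonate (C1, C2 and the carboxyl) and (E)-non-3-en-2-one (C3 to C6 and the pentyl chain). A tandem Michael addition and Claisen cyclisation forms the C1–C6 and C2–C3 bonds and closes ring B as a cyclohexanedione ester in one operation; dehydrogenation then gives benzyl olivetolate. Both precursors are commercial, and benzyl groups are removed together at the end.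

Key step: step 1

Remark: the target has no stereocentre; compound 4 is written as one enol tautomer of the racemic 2,4-dione, and its C6 centre is erased in step 2.

Step 1
Reactants: 1 dibenzyl malonate; 2 (E)-non-3-en-2-one
Product: 4 benzyl 2-hydroxy-4-oxo-6-pentylcyclohex-1-ene-1-carboxylate (racemic), via Michael adduct 3 (not isolated)
Conditions: NaH, BnOH, THF, 0 °C; 1, then 2, 0 °C to 65 °C; cold aq. HCl
Reagents that add atoms: none
Why: Sodium benzyloxide deprotonates the malonate, whose anion adds in conjugate fashion to the pentyl-bearing β-carbon of the enone to give adduct 3; proton exchange then produces the methyl-side ketone enolate, which attacks one benzyl ester carbonyl and expels benzyloxide. This is the classical malonate–enone Michael–Claisen (Dieckmann-type) annulation to 6-alkylcyclohexane-1,3-dione carboxylates, run here with the benzyl ester and its matching alkoxide so that ester exchange is degenerate. Ring B closes in a 6-exo-trig mode on the ester carbonyl and is pulled forward by deprotonation of the product to its stabilised dione enolate. The one new stereocentre (C6) is formed without control, which does not matter because it becomes sp2 in step 2. The required regiochemistry (C1–C6 and C2–C3 bonds) follows from polarity and ring size: the malonate carbon can only attack the β-carbon, and only the methyl enolate can reach an ester carbonyl through a six-membered transition state, the internal enolate being limited to a four-membered ring. Water is excluded until the cold acidic quench so that the β-keto ester is not hydrolysed and decarboxylated.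

Step 2
Reactants: 4 benzyl 2-hydroxy-4-oxo-6-pentylcyclohex-1-ene-1-carboxylate
Product: 5 benzyl 2,4-dihydroxy-6-pentylbenzoate (benzyl olivetolate)
Conditions: I2 (0.2 equiv), DMSO, 80 °C
Reagents that add atoms: none
Why: Iodine-catalysed dehydrogenative aromatisation of a cyclohexane-1,3-dione: iodination of the enol and loss of HI should give the resorcinol tautomer while DMSO re-oxidises HI to I2, and the catalytic iodine load and weakly acidic medium should spare both the benzyl ester and the electron-rich product ring.

Step 3
Reactants: 6 5-propylresorcinol
Product: 8 2,4-dihydroxy-6-propylbenzaldehyde, via aryl iminium chloride 7 (not isolated)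
Conditions: POCl3, DMF, MeCN, 0 °C to rt; then H2O, 50 °C
Reagents that add atoms: N,N-dimethylformamide, CN(C)C=O; water, O
Why: Vilsmeier–Haack formylation: the chloroiminium electrophile should attack the ring position ortho to one hydroxyl and para to the other (next to the propyl group) in preference to the more hindered position between the two hydroxyls, and water then hydrolyses iminium salt 7 to the aldehyde.

Step 4
Reactants: 8 2,4-dihydroxy-6-propylbenzaldehyde
Product: 9 2-hydroxy-4-methoxy-6-propylbenzaldehyde
Conditions: MeI (1.05 equiv), K2CO3 (1.0 equiv), acetone, rt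
Reagents that add atoms: iodomethane, CI
Why: Williamson ether synthesis made regioselective by hydrogen bonding: the 4-hydroxyl para to the formyl group is the more acidic and is free, whereas the 2-hydroxyl is tied to the carbonyl oxygen and should not react with one equivalent of MeI at room temperature.

Step 5
Reactants: 9 2-hydroxy-4-methoxy-6-propylbenzaldehyde
Product: 10 2-(benzyloxy)-4-methoxy-6-propylbenzaldehyde
Conditions: BnBr, K2CO3, DMF, 60 °C
Reagents that add atoms: benzyl bromide, BrCc1ccccc1
Why: Williamson benzylation of the remaining chelated phenol, which the more polar solvent and heat should drive to completion; the aldehyde has no α-hydrogen and is inert to carbonate.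

Step 6
Reactants: 10 2-(benzyloxy)-4-methoxy-6-propylbenzaldehyde
Product: 11 2-(benzyloxy)-4-methoxy-6-propylbenzoic acid
Conditions: NaClO2, NaH2PO4, 2-methylbut-2-ene, t-BuOH/H2O, rt
Reagents that add atoms: sodium chlorite, [Na+].[O-]Cl=O
Why: Pinnick (Lindgren) chlorite oxidation of an aromatic aldehyde to the acid, with 2-methylbut-2-ene trapping HOCl so that the electron-rich ring is not chlorinated and the benzyl ether is untouched.

Step 7
Reactants: 5 benzyl 2,4-dihydroxy-6-pentylbenzoate; 11 2-(benzyloxy)-4-methoxy-6-propylbenzoic acid
Product: 13 benzyl 4-{[2-(benzyloxy)-4-methoxy-6-propylbenzoyl]oxy}-2-hydroxy-6-pentylbenzoate, via mixed trifluoroacetic anhydride 12 (not isolated)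
Conditions: (CF3CO)2O, toluene, 0 °C to rt; aq. NaHCO3 work-up
Reagents that add atoms: none
Why: Depside-type esterification through a mixed trifluoroacetic anhydride: the electron-rich, doubly ortho-substituted aroyl group of 12 is transferred to the free 4-hydroxyl of 5, while the 2-hydroxyl, hydrogen-bonded to and flanked by the benzyl ester, should stay unacylated and any aryl trifluoroacetate is cleaved in the bicarbonate work-up.

Step 8
Reactants: 13 benzyl 4-{[2-(benzyloxy)-4-methoxy-6-propylbenzoyl]oxy}-2-hydroxy-6-pentylbenzoate
Product: 14 benzyl 4-{[2-(benzyloxy)-4-methoxy-6-propylbenzoyl]oxy}-2-methoxy-6-pentylbenzoate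
Conditions: MeI, K2CO3, DMF, rt to 40 °C
Reagents that add atoms: iodomethane, CI
Why: Williamson methylation of the only free (chelated) hydroxyl; the depside carbonyl is shielded by its two ortho substituents and no external nucleophile is present, so the aryl ester and both benzyl groups should survive.

Step 9
Reactants: 14 benzyl 4-{[2-(benzyloxy)-4-methoxy-6-propylbenzoyl]oxy}-2-methoxy-6-pentylbenzoate
Product: 15 4-[(2-hydroxy-4-methoxy-6-propylbenzoyl)oxy]-2-methoxy-6-pentylbenzoic acid (CNP0522224.0)
Conditions: H2 (1 atm), palladium on carbon (10% Pd/C), EtOAc, rt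
Reagents that add atoms: none
Why: Catalytic hydrogenolysis cleaves the benzyl ester and the benzyl aryl ether in one operation and should leave the aryl ester link and the methyl ethers intact.

Compound list
1 | dibenzyl malonate | O=C(CC(=O)OCc1ccccc1)OCc1ccccc1 | starting material
2 | (E)-non-3-en-2-one | CCCCC/C=C/C(C)=O | starting material
3 | dibenzyl 2-(2-oxononan-4-yl)propanedioate (racemic) | CCCCCC(CC(C)=O)C(C(=O)OCc1ccccc1)C(=O)OCc1ccccc1 | intermediate (not isolated)
4 | benzyl 2-hydroxy-4-oxo-6-pentylcyclohex-1-ene-1-carboxylate (racemic; enol form of the 2,4-dione) | CCCCCC1CC(=O)CC(O)=C1C(=O)OCc1ccccc1 | intermediate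
5 | benzyl 2,4-dihydroxy-6-pentylbenzoate | CCCCCc1cc(O)cc(O)c1C(=O)OCc1ccccc1 | intermediate
6 | 5-propylresorcinol | CCCc1cc(O)cc(O)c1 | starting material
7 | (2,4-dihydroxy-6-propylbenzylidene)dimethyliminium chloride | CCCc1cc(O)cc(O)c1C=[N+](C)C.[Cl-] | intermediate (not isolated)
8 | 2,4-dihydroxy-6-propylbenzaldehyde | CCCc1cc(O)cc(O)c1C=O | intermediate
9 | 2-hydroxy-4-methoxy-6-propylbenzaldehyde | CCCc1cc(OC)cc(O)c1C=O | intermediate
10 | 2-(benzyloxy)-4-methoxy-6-propylbenzaldehyde | CCCc1cc(OC)cc(OCc2ccccc2)c1C=O | intermediate
11 | 2-(benzyloxy)-4-methoxy-6-propylbenzoic acid | CCCc1cc(OC)cc(OCc2ccccc2)c1C(=O)O | intermediate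
12 | 2-(benzyloxy)-4-methoxy-6-propylbenzoic trifluoroacetic anhydride | CCCc1cc(OC)cc(OCc2ccccc2)c1C(=O)OC(=O)C(F)(F)F | intermediate (not isolated)
13 | benzyl 4-{[2-(benzyloxy)-4-methoxy-6-propylbenzoyl]oxy}-2-hydroxy-6-pentylbenzoate | CCCCCc1cc(OC(=O)c2c(OCc3ccccc3)cc(OC)cc2CCC)cc(O)c1C(=O)OCc1ccccc1 | intermediate
14 | benzyl 4-{[2-(benzyloxy)-4-methoxy-6-propylbenzoyl]oxy}-2-methoxy-6-pentylbenzoate | CCCCCc1cc(OC(=O)c2c(OCc3ccccc3)cc(OC)cc2CCC)cc(OC)c1C(=O)OCc1ccccc1 | intermediate
15 | 4-[(2-hydroxy-4-methoxy-6-propylbenzoyl)oxy]-2-methoxy-6-pentylbenzoic acid | CCCCCc1cc(OC(=O)c2c(O)cc(OC)cc2CCC)cc(OC)c1C(=O)O | target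

Total step count: 9. Longest linear sequence: 7 steps (steps 3, 4, 5, 6, 7, 8, 9, from 5-propylresorcinol); the ring B arm reaches the target in 5 steps (steps 1, 2, 7, 8, 9).

Steps most likely to fail

Step 1. The Claisen closure may not keep pace with reversal of the conjugate addition and with base-induced self-condensation of the enone, and the β-keto ester may be hydrolysed and decarboxylated during isolation. The fallback sets out from 2 and returns at 4. The annulation is run in its classical methyl ester form (dimethyl malonate, NaOMe, MeOH, reflux). It passes through dimethyl 2-(2-oxononan-4-yl)propanedioate F1 and should give methyl 2-hydroxy-4-oxo-6-pentylcyclohex-1-ene-1-carboxylate F2, isolated as its sodium enolate and then acidified. The benzyl ester is installed only after ring formation, by thermal β-keto ester transesterification of F2 through the acylketene (BnOH, toluene, reflux, methanol distilled off), which should give 4.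

Step 7. Trifluoroacetylation of the phenol, C-acylation of the electron-rich ring B under the acidic conditions, or slow transfer of the hindered aroyl group may erode the yield. The fallback sets out from 11 and returns at 13. Acid 11 is converted with oxalyl chloride and catalytic DMF in CH2Cl2 into 2-(benzyloxy)-4-methoxy-6-propylbenzoyl chloride F3. F3 is then added to the mono-potassium phenoxide of 5 (K2CO3, one equivalent, acetone, 0 °C to rt). This replaces acid-promoted acyl transfer by base-mediated O-acylation, in which only the more acidic, unchelated 4-hydroxyl is deprotonated and ring carbon acylation is not expected.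

Step 8. Alkylation of the hydrogen-bonded hydroxyl may be sluggish, and at the temperature then needed carbonate-mediated acyl transfer could break the depside ester. The fallback sets out from 5 and returns at 14, with the methyl group placed before the two rings are joined. Selective 4-O-allylation of 5 (allyl bromide, K2CO3, acetone, reflux) should give benzyl 4-(allyloxy)-2-hydroxy-6-pentylbenzoate F4. Methylation (MeI, K2CO3, DMF, 50 °C) should give benzyl 4-(allyloxy)-2-methoxy-6-pentylbenzoate F5. Deallylation with catalytic Pd(PPh3)4 and morpholine in THF should give benzyl 4-hydroxy-2-methoxy-6-pentylbenzoate F6. F6 is then esterified with 11 under the conditions of step 7 (via 12) to give 14.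

Further compounds
F1 | step 1 | dimethyl 2-(2-oxononan-4-yl)propanedioate (racemic) | CCCCCC(CC(C)=O)C(C(=O)OC)C(=O)OC
F2 | step 1 | methyl 2-hydroxy-4-oxo-6-pentylcyclohex-1-ene-1-carboxylate (racemic) | CCCCCC1CC(=O)CC(O)=C1C(=O)OC
F3 | step 7 | 2-(benzyloxy)-4-methoxy-6-propylbenzoyl chloride | CCCc1cc(OC)cc(OCc2ccccc2)c1C(=O)Cl
F4 | step 8 | benzyl 4-(allyloxy)-2-hydroxy-6-pentylbenzoate | CCCCCc1cc(OCC=C)cc(O)c1C(=O)OCc1ccccc1
F5 | step 8 | benzyl 4-(allyloxy)-2-methoxy-6-pentylbenzoate | CCCCCc1cc(OCC=C)cc(OC)c1C(=O)OCc1ccccc1
F6 | step 8 | benzyl 4-hydroxy-2-methoxy-6-pentylbenzoate | CCCCCc1cc(O)cc(OC)c1C(=O)OCc1ccccc1
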